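## The problem

Locants without a prime refer to the phthalide (C1 carbonyl, O2, C3, C3a–C7a), single primes to the hexyl chain (C1′–C6′) and double primes to the spiroketal (O1″–C9″; ring A = O1″–C5″ with the chain on C2″, ring B = C5″–C9″ with the methyl on C7″); the same locants are used for the fragments.

Target 17 consists of a 5,7-dimethoxyphthalide and a 2,7-disubstituted 1,6-dioxaspiro[4.4]nonane joined only by a saturated six-carbon chain. The task is therefore to build a long tether with a ring system at each end, not a fused skeleton. There are four stereocentres, all S: C3, C2″, C5″ and C7″. C3 lies seven bonds from C2″, so neither ring system can direct the other, and C3 must be set by a reagent or catalyst. C2″ and C7″ are secondary carbinol carbons and can be brought in as epoxides. C5″ is the ketal carbon of a five-membered spiroketal, which has no strong anomeric or steric bias. Both C5″ epimers must therefore be expected at equilibrium, and the 5″S isomer (chain on C2″ cis to O6″, methyl on C7″ cis to O1″) has to be isolated and then kept away from acid. The spiroketal is sensitive to protic and Lewis acids, the lactone to strong nucleophiles and bases, and the dimethoxyarene to electrophilic halogen and oxidants. The enabling feature is that C3 is a benzylic carbinol carbon on C3a, and C3a is ortho to C7a, which carries the carbonyl C1. A metal at C3a next to an ester at C7a therefore converts an aldehyde into the lactone by forming C3–C3a and then O2–C1, and the free C4–H leaves the metallated carbon unhindered.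

## Retrosynthesis

**Lactone ring and C3 (17 ⇒ 5 + 15).** The first cut removes C3–C3a and O2–C1 together. Cutting C3–C1′ instead would require an alkyl-metal made from the whole spiroketal chain, used in excess on the more valuable partner. Cutting inside the hexyl chain (olefination, then hydrogenation) costs two steps and still leaves C3 to be made on a separate phthalide fragment. The chosen cut removes a ring and the only isolated stereocentre at once. It leaves methyl 2-iodo-4,6-dimethoxybenzoate 5, which is achiral, and aldehyde 15, which carries only the spiroketal stereocentres. The forward reaction must add an aryl-metal to an unbranched aliphatic aldehyde with catalyst-controlled face selection, let alkoxide 16 close onto the ester, and leave C5″ untouched.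

**Aldehyde (15 ⇒ 13).** The aldehyde carbon (the future C3) is traced back to the internal carbon of a terminal alkene, cleaved by ozonolysis through ozonide 14. An alkene is preferred to a protected alcohol because it survives organolithium and aqueous acid, needs no protecting-group steps and is already present in commercial epoxide 6. The forward step must be non-acidic so that C5″ is not scrambled.

**Spiroketal (13 ⇒ 12 ⇒ 11).** Cutting C5″–O1″ and C5″–O6″ opens both rings to dihydroxy ketone 12, which is handled as its dimethylhydrazone 11. No other cut offers better control of C5″, so the simplest one is taken. The precursor is acyclic with two carbinol stereocentres. The forward step is an acid-mediated hydrolysis and spiroketalisation under equilibrium control, followed by separation of the C5″ epimers and recycling of the wrong one.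

**Carbon chain (11 ⇒ 8 + 7 + 9).** C3″–C4″ and C8″–C9″ join the two α-carbons of acetone to the terminal carbons of two epoxides. A hydrazone azaenolate places the carbonyl carbon exactly three carbons from each carbinol, which a dithiane linchpin would not. Acetone dimethylhydrazone 8 is opened first by epoxide 7 (giving alkoxide 10) and then by (S)-propylene oxide 9. The forward step needs the second deprotonation to occur at the remaining methyl group.

**Epoxide (7 ⇒ 6).** The C2″ configuration is taken from racemic 1,2-epoxy-9-decene 6 by hydrolytic kinetic resolution, one step from a bulk chemical.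

**Arene (5 ⇒ 4 ⇒ 3 ⇒ 1).** The ester carbon C1 is introduced as a formyl group on 1-iodo-3,5-dimethoxybenzene 1 (through iminium salt 2), giving aldehyde 3, which is oxidised to acid 4 and O-methylated to 5. The iodine is present from the start, so the only selectivity required is formylation para to one methoxy group and ortho to the other.

## Roads not taken

**Alternative 1:** The cut is C3″–C4″ and C8″–C9″. The forward key step is the one-pot opening of epoxides 9 and 7 by twice-lithiated hydrazone 8, giving (2S,8S)-5-(2,2-dimethylhydrazinylidene)hexadec-15-ene-2,8-diol A1, which is the same compound as 11 in the chosen route.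
- Merits: a three-component assembly of every spiroketal carbon, with two of the four stereocentres taken unchanged from epoxides and no asymmetric catalysis.
- Weak points: it says nothing about C3, the lactone or the union with the arene. A phthalide cannot be carried through azaenolate chemistry, so the arene must be attached afterwards in any case. C5″ is not controlled.
- Comparison: in reliability this step is better than the chosen key step. The chosen plan keeps it as step 5 and sets against it a key step that solves the remaining problem (C3, the lactone and the fragment union) in one operation.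

**Alternative 2:** The cut is C7–C7a and C3a–C4 of the benzene ring. In the forward key step 1,3-dimethoxycyclohexa-1,3-diene A3 and methyl (4S)-4-(tert-butyldimethylsilyloxy)-10-[(2S,5S,7S)-7-methyl-1,6-dioxaspiro[4.4]nonan-2-yl]dec-2-ynoate A4 undergo thermal [4+2] cycloaddition and lose ethene. This gives silyl ether A2, methyl 2-{(1S)-1-(tert-butyldimethylsilyloxy)-7-[(2S,5S,7S)-7-methyl-1,6-dioxaspiro[4.4]nonan-2-yl]heptyl}-4,6-dimethoxybenzoate, which desilylation and lactonisation would turn into 17.
- Merits: the regiochemistry is secured by polarisation, since both methoxy groups of A3 make its unsubstituted diene terminus nucleophilic and it bonds to the β-carbon of A4. C3 would come from asymmetric addition of an ester-bearing terminal alkyne to aldehyde 15, which is better documented for unbranched aliphatic aldehydes than asymmetric cobalt arylation. On this point the alternative is stronger.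
- Weak points: four operations from 15 instead of one (alkynylation, silylation, cycloaddition, desilylation with lactonisation). The propargylic silyl ether and the spiroketal must survive a hot cycloaddition. A3 must be prepared by dissolving-metal reduction and isomerisation, and it is hydrolytically fragile. An arene is built that can be bought.
- Comparison: the chosen plan sets brevity and a purchased arene against the firmer stereocontrol of this alternative, and it carries a ketone-reduction fallback for C3.

**Alternative 3:** The cut is C5″–O6″ and C2″–O1″. In the forward key step (3S)-3-[(5S,6E,13S)-5,13-dihydroxy-10-oxotetradec-6-en-1-yl]-5,7-dimethoxy-2-benzofuran-1(3H)-one A6 is cyclised with PdCl2(MeCN)2 (divalent palladium). The C13′ hydroxyl forms the ring B hemiketal, whose hydroxyl attacks the palladium-bound alkene with loss of the allylic hydroxyl. The product is (3S)-5,7-dimethoxy-3-{(5E)-6-[(2R,5S,7S)-7-methyl-1,6-dioxaspiro[4.4]nonan-2-yl]hex-5-en-1-yl}-2-benzofuran-1(3H)-one A5, which hydrogenation would convert into 17. The descriptor at C2″ of A5 is R only because the alkene changes the CIP priorities; the spatial arrangement is that of 17. The 5′S configuration of A6 assumes the usual syn SN2′ course.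
- Merits: C2″ is set by chirality transfer under nearly neutral conditions, water is the only by-product, and the finished spiroketal never meets zinc salts.
- Weak points: the transfer controls C2″ but not C5″, so the epimer problem remains. An extra stereocentre at C5′ must be made enantioselectively only to be destroyed. A6 must already contain the phthalide with C3 set, so the hardest stereocentre comes early in a long linear sequence. A hydrogenation next to a benzylic C–O bond is added at the end.
- Comparison: the alternative is milder toward the spiroketal. The chosen plan is shorter and convergent, and takes C2″ from a one-step resolution.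

Key step: step 8

Assumption: (S,S)-DIPAMP is taken as the ligand antipode that leads to 3S with an unbranched aliphatic aldehyde; the sense of induction is to be confirmed on a simple model aldehyde before step 8, and the R,R ligand is used if it proves opposite.

## Route

Step 1
Reactants: 1 1-iodo-3,5-dimethoxybenzene
Product: 3 2-iodo-4,6-dimethoxybenzaldehyde, via aryl iminium salt 2 (not isolated)
Conditions: POCl3 (1.5 equiv), DMF, 0 → 80 °C; then H2O, 0 °C → rt
Reagents that add atoms: N,N-dimethylformamide, CN(C)C=O; water, O
Why: Vilsmeier–Haack formylation; the chloroiminium electrophile should attack the ring position para to one methoxy group and ortho to the other (next to iodine) in preference to the more crowded position between the two methoxy groups, and iminium salt 2 is hydrolysed on work-up.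

Step 2
Reactants: 3 2-iodo-4,6-dimethoxybenzaldehyde
Product: 4 2-iodo-4,6-dimethoxybenzoic acid
Conditions: NaClO2, NaH2PO4, 2-methyl-2-butene (excess), t-BuOH/THF/H2O, 0 °C → rt
Reagents that add atoms: sodium chlorite, [Na+].[O-]Cl=O
Why: Pinnick oxidation; chlorous acid oxidises the hindered aldehyde without touching the aryl iodide, and the alkene scavenger removes hypochlorous acid before it can chlorinate the electron-rich ring.

Step 3
Reactants: 4 2-iodo-4,6-dimethoxybenzoic acid
Product: 5 methyl 2-iodo-4,6-dimethoxybenzoate
Conditions: MeI, K2CO3, DMF, rt
Reagents that add atoms: iodomethane, CI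
Why: SN2 O-alkylation of the carboxylate; it avoids the tetrahedral intermediate that makes acid-catalysed esterification of a 2,6-disubstituted benzoic acid slow.

Step 4
Reactants: 6 rac-1,2-epoxy-9-decene [rac-2-(oct-7-en-1-yl)oxirane]
Product: 7 (2S)-2-(oct-7-en-1-yl)oxirane
Conditions: (S,S)-(salen)Co(OAc) (0.5 mol%), H2O (0.55 equiv), THF (minimal), 0 °C → rt; distillation from the diol
Reagents that add atoms: none
Why: Jacobsen hydrolytic kinetic resolution; the trivalent cobalt acetate complex of (S,S)-N,N′-bis(3,5-di-tert-butylsalicylidene)cyclohexane-1,2-diamine hydrates the R epoxide selectively, so the S epoxide, which carries the future C2″, is recovered unreacted.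

Step 5
Reactants: 8 acetone N,N-dimethylhydrazone; 7 (2S)-2-(oct-7-en-1-yl)oxirane; 9 (S)-propylene oxide
Product: 11 (2S,8S)-5-(2,2-dimethylhydrazinylidene)hexadec-15-ene-2,8-diol, via lithium alkoxide of mono-adduct 10 (not isolated)
Conditions: 8 (1.1 equiv), n-BuLi (1.1 equiv), THF, −78 → 0 °C; 7 (1.0 equiv), 0 °C → rt; n-BuLi (1.2 equiv), −78 → 0 °C; 9 (1.5 equiv), 0 °C → rt; H2O
Reagents that add atoms: none
Why: Corey–Enders azaenolate alkylation carried out twice; the lithiated hydrazone opens 7 at its terminal carbon by SN2, the second equivalent of base removes a proton from the remaining methyl group of 10 (kinetic deprotonation at the less substituted α-carbon), and the new azaenolate opens 9 in the same way. Both carbinol stereocentres (future C2″ and C7″) are carried over unchanged because only the CH2 carbons of the epoxides are attacked.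

Step 6
Reactants: 11 (2S,8S)-5-(2,2-dimethylhydrazinylidene)hexadec-15-ene-2,8-diol
Product: 13 (2S,5S,7S)-7-methyl-2-(oct-7-en-1-yl)-1,6-dioxaspiro[4.4]nonane, via dihydroxy ketone 12 (not isolated)
Conditions: 1 M aq. HCl, THF, rt; SiO2 chromatography (separation of the C5″ epimers)
Reagents that add atoms: none
Why: Acidic hydrazone hydrolysis releases ketone 12, which closes to the spiroketal by thermodynamic double ketalisation; the carbinol C–O bonds are not broken, so C2″ and C7″ are retained. C5″ forms under equilibrium control and both epimers are expected in comparable amounts; the 5″S isomer 13 is isolated by chromatography and the 5″R isomer is returned to the same acid to re-equilibrate.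

Step 7
Reactants: 13 (2S,5S,7S)-7-methyl-2-(oct-7-en-1-yl)-1,6-dioxaspiro[4.4]nonane
Product: 15 7-[(2S,5S,7S)-7-methyl-1,6-dioxaspiro[4.4]nonan-2-yl]heptanal, via secondary ozonide 14 (not isolated)
Conditions: O3, NaHCO3 (solid), CH2Cl2, −78 °C; PPh3, −78 °C → rt
Reagents that add atoms: ozone, [O-][O+]=O
Why: Ozonolysis by the Criegee mechanism with reductive work-up; the ketal carbon bears no hydrogen, so ozone has no acetal C–H to oxidise, and the hydrogencarbonate buffer keeps the medium non-acidic so that C5″ is not equilibrated.

Step 8
Reactants: 5 methyl 2-iodo-4,6-dimethoxybenzoate; 15 7-[(2S,5S,7S)-7-methyl-1,6-dioxaspiro[4.4]nonan-2-yl]heptanal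
Product: 17 (3S)-5,7-dimethoxy-3-{6-[(2S,5S,7S)-7-methyl-1,6-dioxaspiro[4.4]nonan-2-yl]hexyl}-2-benzofuran-1(3H)-one (the target), via cobalt alkoxide 16 (not isolated)
Conditions: CoI2 (10 mol%), (S,S)-DIPAMP (12 mol%), Zn powder (2.5 equiv), 5 (1.5 equiv), THF, 75 °C
Reagents that add atoms: none
Why: Zinc reduces the divalent cobalt iodide–DIPAMP complex to a monovalent cobalt species, which inserts into the C–I bond of 5 to give an arylcobalt intermediate held by the neighbouring ester carbonyl. Aldehyde 15 coordinates and inserts into the aryl–cobalt bond, forming C3–C3a and cobalt alkoxide 16; the alkoxide then attacks the ester carbon and expels methoxide, forming O2–C1, and zinc returns cobalt to its low-valent state. The closest known reaction type is the cobalt–bisphosphine-catalysed, zinc-mediated reductive coupling of methyl 2-iodobenzoates with aldehydes to 3-substituted phthalides, including its enantioselective form with a P-stereogenic bisphosphine. The lactone ring closes by 5-exo-trig acyl substitution, which the ortho relationship of C3a and C7a makes favourable as soon as the alkoxide exists. The new stereocentre C3 is set by the chiral bisphosphine on cobalt, which distinguishes the two faces of the bound aldehyde during insertion; the spiroketal stereocentres are at least seven bonds away and should exert no influence. The step needs chemoselectivity for the C–I bond over the aldehyde and for addition over simple reduction; the fast oxidative addition of an aryl iodide with a free ortho position (C4–H) and the use of 5 in excess should secure this. It also needs C5″ to stay fixed; the ether solvent ligates the zinc salts and no protic acid is present.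

## Compound list

1 | 1-iodo-3,5-dimethoxybenzene | COc1cc(I)cc(OC)c1 | starting material
2 | (2-iodo-4,6-dimethoxybenzylidene)dimethyliminium dichlorophosphate | COc1cc(I)c(C=[N+](C)C)c(OC)c1.[O-]P(=O)(Cl)Cl | intermediate (not isolated)
3 | 2-iodo-4,6-dimethoxybenzaldehyde | COc1cc(I)c(C=O)c(OC)c1 | intermediate
4 | 2-iodo-4,6-dimethoxybenzoic acid | COc1cc(I)c(C(=O)O)c(OC)c1 | intermediate
5 | methyl 2-iodo-4,6-dimethoxybenzoate | COC(=O)c1c(I)cc(OC)cc1OC | intermediate
6 | rac-1,2-epoxy-9-decene [rac-2-(oct-7-en-1-yl)oxirane] | C=CCCCCCCC1CO1 | starting material
7 | (2S)-2-(oct-7-en-1-yl)oxirane | C=CCCCCCC[C@H]1CO1 | intermediate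
8 | acetone N,N-dimethylhydrazone | CC(C)=NN(C)C | starting material
9 | (S)-propylene oxide | C[C@H]1CO1 | starting material
10 | lithium (5S)-2-(2,2-dimethylhydrazinylidene)tridec-12-en-5-olate | C=CCCCCCC[C@H]([O-])CCC(C)=NN(C)C.[Li+] | intermediate (not isolated)
11 | (2S,8S)-5-(2,2-dimethylhydrazinylidene)hexadec-15-ene-2,8-diol | C=CCCCCCC[C@H](O)CCC(CC[C@H](C)O)=NN(C)C | intermediate
12 | (2S,8S)-2,8-dihydroxyhexadec-15-en-5-one | C=CCCCCCC[C@H](O)CCC(=O)CC[C@H](C)O | intermediate (not isolated)
13 | (2S,5S,7S)-7-methyl-2-(oct-7-en-1-yl)-1,6-dioxaspiro[4.4]nonane | C=CCCCCCC[C@H]1CC[C@]3(CC[C@H](C)O3)O1 | intermediate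
14 | 3-{6-[(2S,5S,7S)-7-methyl-1,6-dioxaspiro[4.4]nonan-2-yl]hexyl}-1,2,4-trioxolane (mixture at the trioxolane carbon) | C1OC(CCCCCC[C@H]2CC[C@]3(CC[C@H](C)O3)O2)OO1 | intermediate (not isolated)
15 | 7-[(2S,5S,7S)-7-methyl-1,6-dioxaspiro[4.4]nonan-2-yl]heptanal | O=CCCCCCC[C@H]1CC[C@]3(CC[C@H](C)O3)O1 | intermediate
16 | methyl 2-{(1S)-1-hydroxy-7-[(2S,5S,7S)-7-methyl-1,6-dioxaspiro[4.4]nonan-2-yl]heptyl}-4,6-dimethoxybenzoate, present as its cobalt alkoxide (SMILES of the neutral hydroxy ester) | COC(=O)c1c(OC)cc(OC)cc1[C@@H](O)CCCCCC[C@H]1CC[C@]3(CC[C@H](C)O3)O1 | intermediate (not isolated)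
17 | (3S)-5,7-dimethoxy-3-{6-[(2S,5S,7S)-7-methyl-1,6-dioxaspiro[4.4]nonan-2-yl]hexyl}-2-benzofuran-1(3H)-one | COc1cc(OC)c2c(c1)[C@H](CCCCCC[C@H]1CC[C@]3(CC[C@H](C)O3)O1)OC2=O | target

## Step count and least certain steps

Total: 8 steps. Longest linear sequence: 5 steps (steps 4–8, from 6); the arene branch is 4 steps (steps 1–3 and 8).

**Step 8 (key step).** The most likely failure is weak enantioface discrimination. An unbranched aliphatic aldehyde offers the catalyst little to distinguish, and any uncatalysed arylzinc addition would erode selectivity further. The resulting C3 epimers differ only at a remote centre and would be hard to separate. A second concern is slow equilibration at C5″ by zinc Lewis acids at 75 °C, and a third is reduction of the aryl iodide. The fallback uses known chemistry, sets out from 15 and 5 and returns at 17. Aldehyde 15 is oxidised under the conditions of step 2 to 7-[(2S,5S,7S)-7-methyl-1,6-dioxaspiro[4.4]nonan-2-yl]heptanoic acid F1. Ethanethiol, DCC and DMAP convert this into S-ethyl 7-[(2S,5S,7S)-7-methyl-1,6-dioxaspiro[4.4]nonan-2-yl]heptanethioate F2. Iodide 5 is converted with Zn dust and LiCl in THF into [3,5-dimethoxy-2-(methoxycarbonyl)phenyl]zinc iodide F3, which is acylated by F2 under PdCl2(PPh3)2 catalysis (Fukuyama coupling). This gives methyl 2,4-dimethoxy-6-{7-[(2S,5S,7S)-7-methyl-1,6-dioxaspiro[4.4]nonan-2-yl]heptanoyl}benzoate F4. Asymmetric transfer hydrogenation of this aryl alkyl ketone with RuCl[(S,S)-TsDPEN](p-cymene) and HCO2Na in aqueous methanol should give hydroxy ester 16, which lactonises to 17 spontaneously or with K2CO3 in methanol. C3 then comes from a reduction whose facial rule for aryl alkyl ketones is well established, at the cost of four steps instead of one.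

**Step 6.** The most likely failure is incomplete chromatographic resolution of the two C5″ epimers, which are non-polar and differ only in the spiro centre, possibly combined with an equilibrium that does not favour 5″S. The fallback sets out from the unseparated product of step 6 and returns at 17. The mixture of 13 and (2S,5R,7S)-7-methyl-2-(oct-7-en-1-yl)-1,6-dioxaspiro[4.4]nonane F5 is taken through steps 7 and 8 unchanged. This gives 15 together with 7-[(2S,5R,7S)-7-methyl-1,6-dioxaspiro[4.4]nonan-2-yl]heptanal F6, and then 17 together with (3S)-5,7-dimethoxy-3-{6-[(2S,5R,7S)-7-methyl-1,6-dioxaspiro[4.4]nonan-2-yl]hexyl}-2-benzofuran-1(3H)-one F7. The polar, UV-active phthalides should be easier to resolve by normal-phase HPLC. F7 can be re-equilibrated with catalytic camphorsulfonic acid in CH2Cl2, which the lactone and aryl ethers tolerate, and separated again. This fallback also corrects any C5″ equilibration during step 8.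

**Step 5.** The most likely failure is an incomplete or misdirected second deprotonation of the aggregated lithium alkoxide, which would leave mono-adduct and give regioisomeric alkylation. The fallback sets out from 9 and 7 and returns at 13. Epoxide 9 is opened with propargylmagnesium bromide (Et2O, −78 → 0 °C) to (2S)-hex-5-yn-2-ol F8. Its dilithio derivative (n-BuLi, 2 equiv, THF/DMPU) opens 7 at the terminal carbon to give (2S,8S)-hexadec-15-en-5-yne-2,8-diol F9. AuCl (monovalent gold, catalytic) with pyridinium p-toluenesulfonate in CH2Cl2 should then effect double hydroalkoxylation onto alkyne carbon C5 (5-exo-dig by the C2 hydroxyl, 5-endo-dig by the C8 hydroxyl). The product is 13 with its C5″ epimer, which are separated as in step 6. This replaces the hydrazone linchpin by an alkyne linchpin and needs no second deprotonation next to an alkoxide.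

## Further compounds

F1 | step 8 | 7-[(2S,5S,7S)-7-methyl-1,6-dioxaspiro[4.4]nonan-2-yl]heptanoic acid | OC(=O)CCCCCC[C@H]1CC[C@]3(CC[C@H](C)O3)O1
F2 | step 8 | S-ethyl 7-[(2S,5S,7S)-7-methyl-1,6-dioxaspiro[4.4]nonan-2-yl]heptanethioate | CCSC(=O)CCCCCC[C@H]1CC[C@]3(CC[C@H](C)O3)O1
F3 | step 8 | [3,5-dimethoxy-2-(methoxycarbonyl)phenyl]zinc iodide | COC(=O)c1c([Zn]I)cc(OC)cc1OC
F4 | step 8 | methyl 2,4-dimethoxy-6-{7-[(2S,5S,7S)-7-methyl-1,6-dioxaspiro[4.4]nonan-2-yl]heptanoyl}benzoate | COC(=O)c1c(OC)cc(OC)cc1C(=O)CCCCCC[C@H]1CC[C@]3(CC[C@H](C)O3)O1
F5 | step 6 | (2S,5R,7S)-7-methyl-2-(oct-7-en-1-yl)-1,6-dioxaspiro[4.4]nonane | C=CCCCCCC[C@H]1CC[C@@]3(CC[C@H](C)O3)O1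
F6 | step 6 | 7-[(2S,5R,7S)-7-methyl-1,6-dioxaspiro[4.4]nonan-2-yl]heptanal | O=CCCCCCC[C@H]1CC[C@@]3(CC[C@H](C)O3)O1
F7 | step 6 | (3S)-5,7-dimethoxy-3-{6-[(2S,5R,7S)-7-methyl-1,6-dioxaspiro[4.4]nonan-2-yl]hexyl}-2-benzofuran-1(3H)-one | COc1cc(OC)c2c(c1)[C@H](CCCCCC[C@H]1CC[C@@]3(CC[C@H](C)O3)O1)OC2=O
F8 | step 5 | (2S)-hex-5-yn-2-ol | C#CCC[C@H](C)O
F9 | step 5 | (2S,8S)-hexadec-15-en-5-yne-2,8-diol | C=CCCCCCC[C@H](O)CC#CCC[C@H](C)O
A1 | alternative 1 | (2S,8S)-5-(2,2-dimethylhydrazinylidene)hexadec-15-ene-2,8-diol | C=CCCCCCC[C@H](O)CCC(CC[C@H](C)O)=NN(C)C
A2 | alternative 2 | methyl 2-{(1S)-1-(tert-butyldimethylsilyloxy)-7-[(2S,5S,7S)-7-methyl-1,6-dioxaspiro[4.4]nonan-2-yl]heptyl}-4,6-dimethoxybenzoate | COc1cc(OC)c(C(=O)OC)c(c1)[C@H](CCCCCC[C@H]1CC[C@]3(CC[C@H](C)O3)O1)O[Si](C)(C)C(C)(C)C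
A3 | alternative 2 | 1,3-dimethoxycyclohexa-1,3-diene | COC1=CC(OC)=CCC1
A4 | alternative 2 | methyl (4S)-4-(tert-butyldimethylsilyloxy)-10-[(2S,5S,7S)-7-methyl-1,6-dioxaspiro[4.4]nonan-2-yl]dec-2-ynoate | COC(=O)C#C[C@H](CCCCCC[C@H]1CC[C@]3(CC[C@H](C)O3)O1)O[Si](C)(C)C(C)(C)C
A5 | alternative 3 | (3S)-5,7-dimethoxy-3-{(5E)-6-[(2R,5S,7S)-7-methyl-1,6-dioxaspiro[4.4]nonan-2-yl]hex-5-en-1-yl}-2-benzofuran-1(3H)-one | COc1cc(OC)c2c(c1)[C@H](CCCC/C=C/[C@H]1CC[C@]3(CC[C@H](C)O3)O1)OC2=O
A6 | alternative 3 | (3S)-3-[(5S,6E,13S)-5,13-dihydroxy-10-oxotetradec-6-en-1-yl]-5,7-dimethoxy-2-benzofuran-1(3H)-one | COc1cc(OC)c2c(c1)[C@H](CCCC[C@H](O)/C=C/CCC(=O)CC[C@H](C)O)OC2=O
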